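**Plan**

1. Numbering (hydroazulene, used for all intermediates): C1 (isopropyl), C2 (secondary angelate), C3, C3a (methyl), C4, C5 (ketone), C6 (methyl, tertiary angelate), C7, C8, C8a; alkene C1=C8a.
2. Retrosynthesis: remove the C2 angelate, take the C2 carbinol back to a ketone, then cut C3a–C8a and C5–C6 together as a (4+3) cycloaddition of a furan (C6–C7–C8–C8a plus its oxygen) with a gold-bound acyloxyallyl cation (C3a–C4–C5), tethered through C1–C2(=O)–C3.
3. Enabling feature: in the seven-membered ring C6 (bears O) and C8a are 1,4-related, and C8a is β to the C2 carbonyl of the five-membered ring. They are therefore the two α-carbons of a 2-methylfuran, whose oxygen stays on C6 and leaves C8a by β-elimination to give C1=C8a.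
4. Forward: a chain is built (nitroaldol condensation, Cu-catalysed conjugate addition, nitrile-oxide cycloaddition as masked aldol, angelate, propargyl-to-allenyl ester shift); one cycloaddition then closes the five- and the seven-membered ring; the bridge alkene is reduced, the bridge is opened with angelate transfer from the C5 enol to the C6 alkoxide, and C2 is reduced and esterified.
5. Stereochemistry: the isopropyl-bearing C1 centre (asymmetric conjugate addition) directs the furan face and hence C3a and C6, and is then erased as C1=C8a; C2 comes from a CBS reduction.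

Key step: step 8

Assumption: trimethyl(3-methylbut-3-en-1-yn-1-yl)silane (6) is taken as purchased; otherwise it is one silylation from 2-methylbut-1-en-3-yne.

**Step 1**
Reactants: 1 5-methylfuran-2-carbaldehyde; 2 nitromethane
Product: 3 2-methyl-5-[(E)-2-nitroethenyl]furan
Conditions: NH4OAc (0.3 equiv), MeNO2 (solvent), 90 °C
Reagents that add atoms: none
Why: Henry (nitroaldol) condensation of an electron-rich heteroaryl aldehyde, in which dehydration under the conditions should give the conjugated (E)-nitroalkene.

**Step 2**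
Reactants: 3 2-methyl-5-[(E)-2-nitroethenyl]furan; 4 diisopropylzinc
Product: 5 2-methyl-5-[(2R)-3-methyl-1-nitrobutan-2-yl]furan
Conditions: Cu(OTf)2 (2 mol%), chiral binaphthol-derived phosphoramidite ligand (4 mol%, the enantiomer that delivers the (R) product), toluene, −30 °C; aq. NH4Cl
Reagents that add atoms: none
Why: copper-catalysed asymmetric conjugate addition of a dialkylzinc to a β-heteroaryl nitroalkene, in which the ligand-bound copper delivers isopropyl to one alkene face and so sets the (R) centre (C1) that later steers the cycloaddition.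

**Step 3**
Reactants: 5 2-methyl-5-[(2R)-3-methyl-1-nitrobutan-2-yl]furan; 6 trimethyl(3-methylbut-3-en-1-yn-1-yl)silane
Product: 8 silylalkynyl isoxazoline (both C5 epimers), via nitrile oxide 7 (not isolated)
Conditions: PhNCO (2.2 equiv), Et3N (cat.), 6 (3 equiv), toluene, 23 → 50 °C
Reagents that add atoms: none
Why: Mukaiyama dehydration of the primary nitroalkane followed by 1,3-dipolar cycloaddition of the nitrile oxide to the 1,1-disubstituted alkene (oxygen to the substituted carbon) should give an isoxazoline that is a masked aldol, carrying C2 at the ketone level and C3a with its oxygen; the epimers at the new carbon converge in step 7.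

**Step 4**
Reactants: 8 silylalkynyl isoxazoline
Product: 10 silylated hydroxy ketone, via hydroxy ketimine 9 (not isolated)
Conditions: SmI2 (2.5 equiv), THF, 0 °C; then B(OH)3, MeOH/H2O, 23 °C
Reagents that add atoms: water (O)
Why: reductive N–O cleavage of the isoxazoline and boric-acid-buffered hydrolysis of the ketimine should release the β-hydroxy ketone under conditions too mild to enolise the α-furyl centre.

**Step 5**
Reactants: 10 silylated hydroxy ketone
Product: 11 (6S)-3-hydroxy-3,7-dimethyl-6-(5-methylfuran-2-yl)oct-1-yn-5-one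
Conditions: Bu4NF, AcOH (1:1), THF, 0 °C
Reagents that add atoms: none
Why: fluoride protodesilylation of the alkynylsilane, buffered with acetic acid so that the tertiary aldol does not undergo retro-aldol cleavage.

**Step 6**
Reactants: 11 (6S)-3-hydroxy-3,7-dimethyl-6-(5-methylfuran-2-yl)oct-1-yn-5-one; 12 angelic acid
Product: 13 (6S)-3,7-dimethyl-6-(5-methylfuran-2-yl)-5-oxooct-1-yn-3-yl (2Z)-2-methylbut-2-enoate
Conditions: 12, 2,4,6-Cl3C6H2COCl, Et3N, toluene, 23 °C; 11, LiN(SiMe3)2, THF, −78 °C; combined, −78 → −40 °C
Reagents that add atoms: none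
Why: acylation of the tertiary lithium alkoxide by the Yamaguchi-type mixed anhydride at its unhindered angeloyl carbonyl, at low temperature and without a nucleophilic catalyst, should keep the aldol intact and the Z alkene unisomerised.

**Step 7**
Reactants: 13 tertiary propargylic angelate
Product: 14 (6S)-3,7-dimethyl-6-(5-methylfuran-2-yl)-5-oxoocta-1,2-dien-1-yl (2Z)-2-methylbut-2-enoate
Conditions: AgBF4 (5 mol%), CH2Cl2, 23 °C, dark
Reagents that add atoms: none
Why: silver-catalysed [3,3]-sigmatropic 1,3-acyloxy shift (Saucy–Marbet type) of a tertiary propargylic ester with a terminal alkyne should give the 1-acyloxyallene and so place the oxygen on C5.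

**Step 8**
Reactants: 14 allenyl angelate
Product: 15 (1S,2S,5R,8S)-5,8-dimethyl-3-oxo-2-(propan-2-yl)-11-oxatricyclo[6.2.1.0(1,5)]undeca-6,9-dien-7-yl (2Z)-2-methylbut-2-enoate
Conditions: chloro[1,3-bis(2,6-diisopropylphenyl)imidazol-2-ylidene]gold (IPrAuCl, 5 mol%), AgSbF6 (5 mol%), CH2Cl2, −20 → 23 °C
Reagents that add atoms: none
Why: IPrAu+ binds the allenyl ester and opens it to a planar gold-bound allyl cation over C3a–C4–C5 (both allene epimers converge), which adds across the 2,5-positions of the furan in an asynchronous (4+3) cycloaddition; the seven-membered gold carbene at C4 then takes the hydrogen geminal to the acyloxy group by 1,2-shift and releases the C4=C5 enol ester and the catalyst. The closest known reaction type is the gold-catalysed intramolecular (4+3) cycloaddition of allenes, including 1-acyloxyallenes made from propargyl esters, with three-atom-tethered furans and dienes. The cyclopentanone closes by 5-exo attack of the tethered furan α-carbon on the allyl terminus C3a, and the seven-membered ring closes in the same event as an oxygen-bridged (8-oxabicyclo[3.2.1]) ring. The bridgeheads C6 and C8a are fixed relative to each other by the suprafacial addition to the furan, their absolute sense by the (S) centre at C1, whose isopropyl group points away from the incoming cation, and C3a by addition in the compact mode with the tether carbon outward, which puts its methyl group syn to the oxygen bridge. The step needs the (4+3) path rather than Friedel–Crafts substitution, closure through C4 or 1,2-acyloxy shift, and the compact rather than the extended mode: both furan α-positions are substituted, the strongly donating N-heterocyclic carbene ligand and the readily migrating hydrogen on the oxygen-bearing C5 favour the (4+3) path, and only the compact mode staggers all groups about the two forming bonds, whereas the extended mode eclipses the inward C3a methyl with furan C3–H and the outward acyloxy group with the furan methyl.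

**Step 9**
Reactants: 15 cycloadduct
Product: 16 (1S,2S,5R,8S)-5,8-dimethyl-3-oxo-2-(propan-2-yl)-11-oxatricyclo[6.2.1.0(1,5)]undec-6-en-7-yl (2Z)-2-methylbut-2-enoate
Conditions: KO2CN=NCO2K, AcOH, MeOH/CH2Cl2, 0 → 23 °C
Reagents that add atoms: none
Why: diimide reduction (concerted syn hydrogen transfer) should be selective for the strained cis-disubstituted bridge alkene over the trisubstituted enol-ester and angelate alkenes, and it is done under acidic conditions before the bridge is opened so that no dienone forms.

**Step 10**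
Reactants: 16 dihydro cycloadduct
Product: 18 (3aR,6S)-3a,6-dimethyl-2,5-dioxo-1-(propan-2-yl)-2,3,3a,4,5,6,7,8-octahydroazulen-6-yl (2Z)-2-methylbut-2-enoate, via hydroxy enol ester 17 (not isolated)
Conditions: DBU (1.5 equiv), CH2Cl2, 0 → 23 °C
Reagents that add atoms: none
Why: E1cB opening (enolisation of the C2 ketone toward C1 expels the bridge oxygen from C8a) should give the C1=C8a enone and the C6 alkoxide, which takes the angeloyl group from the neighbouring C5 enol ester through a five-membered tetrahedral intermediate (O-to-O acyl migration) and so unveils the C5 ketone with C6 unchanged.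

**Step 11**
Reactants: 18 dione angelate
Product: 19 (2S,3aR,6S)-2-hydroxy-3a,6-dimethyl-5-oxo-1-(propan-2-yl)-2,3,3a,4,5,6,7,8-octahydroazulen-6-yl (2Z)-2-methylbut-2-enoate
Conditions: (R)-Me-CBS oxazaborolidine (20 mol%), catecholborane (1.5 equiv), toluene, −78 °C
Reagents that add atoms: none
Why: Corey–Bakshi–Shibata 1,2-reduction of the enone carbonyl (alkenyl side large, CH2 side small) should deliver hydride anti to the angular methyl and give (2S), reagent and substrate control being matched, while the C5 ketone between the quaternary C6 and the neopentyl C4 should not react at −78 °C.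

**Step 12**
Reactants: 19 hydroxy ketone angelate; 12 angelic acid
Product: 20 CNP0193302.1
Conditions: 12, 2,4,6-Cl3C6H2COCl, Et3N, toluene, 23 °C; then 19, toluene, 70 °C
Reagents that add atoms: none
Why: Yamaguchi-type esterification through the mixed anhydride without DMAP should acylate the hindered allylic alcohol with retention at C2 and without Z to E isomerisation of either angelate.

**Compound list**

1 | 5-methylfuran-2-carbaldehyde | Cc1ccc(C=O)o1 | starting material
2 | nitromethane | C[N+](=O)[O-] | starting material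
3 | 2-methyl-5-[(E)-2-nitroethenyl]furan | Cc1ccc(/C=C/[N+](=O)[O-])o1 | intermediate
4 | diisopropylzinc | CC(C)[Zn]C(C)C | starting material
5 | 2-methyl-5-[(2R)-3-methyl-1-nitrobutan-2-yl]furan | Cc1ccc([C@H](C(C)C)C[N+](=O)[O-])o1 | intermediate
6 | trimethyl(3-methylbut-3-en-1-yn-1-yl)silane | C=C(C)C#C[Si](C)(C)C | starting material
7 | (2R)-3-methyl-2-(5-methylfuran-2-yl)butanenitrile N-oxide | Cc1ccc([C@H](C(C)C)C#[N+][O-])o1 | intermediate
8 | 5-methyl-3-[(1R)-2-methyl-1-(5-methylfuran-2-yl)propyl]-5-[(trimethylsilyl)ethynyl]-4,5-dihydro-1,2-oxazole (both C5 epimers) | Cc1ccc([C@H](C(C)C)C2=NOC(C)(C#C[Si](C)(C)C)C2)o1 | intermediate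
9 | (6R)-5-imino-3,7-dimethyl-6-(5-methylfuran-2-yl)-1-(trimethylsilyl)oct-1-yn-3-ol (both C3 epimers) | Cc1ccc([C@H](C(C)C)C(=N)CC(C)(O)C#C[Si](C)(C)C)o1 | intermediate
10 | (6S)-3-hydroxy-3,7-dimethyl-6-(5-methylfuran-2-yl)-1-(trimethylsilyl)oct-1-yn-5-one (both C3 epimers) | Cc1ccc([C@H](C(C)C)C(=O)CC(C)(O)C#C[Si](C)(C)C)o1 | intermediate
11 | (6S)-3-hydroxy-3,7-dimethyl-6-(5-methylfuran-2-yl)oct-1-yn-5-one (both C3 epimers) | Cc1ccc([C@H](C(C)C)C(=O)CC(C)(O)C#C)o1 | intermediate
12 | angelic acid, (2Z)-2-methylbut-2-enoic acid | C/C=C(/C)C(=O)O | starting material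
13 | (6S)-3,7-dimethyl-6-(5-methylfuran-2-yl)-5-oxooct-1-yn-3-yl (2Z)-2-methylbut-2-enoate (both C3 epimers) | Cc1ccc([C@H](C(C)C)C(=O)CC(C)(OC(=O)/C(C)=C\C)C#C)o1 | intermediate
14 | (6S)-3,7-dimethyl-6-(5-methylfuran-2-yl)-5-oxoocta-1,2-dien-1-yl (2Z)-2-methylbut-2-enoate (both allene epimers) | Cc1ccc([C@H](C(C)C)C(=O)CC(C)=C=COC(=O)/C(C)=C\C)o1 | intermediate
15 | (1S,2S,5R,8S)-5,8-dimethyl-3-oxo-2-(propan-2-yl)-11-oxatricyclo[6.2.1.0(1,5)]undeca-6,9-dien-7-yl (2Z)-2-methylbut-2-enoate | C/C=C(/C)C(=O)OC1=C[C@@]2(C)CC(=O)[C@@H](C(C)C)[C@]23O[C@@]1(C)C=C3 | intermediate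
16 | (1S,2S,5R,8S)-5,8-dimethyl-3-oxo-2-(propan-2-yl)-11-oxatricyclo[6.2.1.0(1,5)]undec-6-en-7-yl (2Z)-2-methylbut-2-enoate | C/C=C(/C)C(=O)OC1=C[C@@]2(C)CC(=O)[C@@H](C(C)C)[C@]23O[C@@]1(C)CC3 | intermediate
17 | (3aR,6S)-6-hydroxy-3a,6-dimethyl-2-oxo-1-(propan-2-yl)-2,3,3a,6,7,8-hexahydroazulen-5-yl (2Z)-2-methylbut-2-enoate | C/C=C(/C)C(=O)OC1=C[C@@]2(C)CC(=O)C(C(C)C)=C2CC[C@]1(C)O | intermediate
18 | (3aR,6S)-3a,6-dimethyl-2,5-dioxo-1-(propan-2-yl)-2,3,3a,4,5,6,7,8-octahydroazulen-6-yl (2Z)-2-methylbut-2-enoate | O=C1C[C@]2(C)CC(=O)[C@@](C)(OC(=O)/C(C)=C\C)CCC2=C1C(C)C | intermediate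
19 | (2S,3aR,6S)-2-hydroxy-3a,6-dimethyl-5-oxo-1-(propan-2-yl)-2,3,3a,4,5,6,7,8-octahydroazulen-6-yl (2Z)-2-methylbut-2-enoate | O[C@H]1C[C@]2(C)CC(=O)[C@@](C)(OC(=O)/C(C)=C\C)CCC2=C1C(C)C | intermediate
20 | CNP0193302.1, (2S,3aR,6S)-3a,6-dimethyl-5-oxo-1-(propan-2-yl)-2,3,3a,4,5,6,7,8-octahydroazulene-2,6-diyl bis[(2Z)-2-methylbut-2-enoate] | C/C=C(/C)C(=O)O[C@H]1C[C@]2(C)CC(=O)[C@@](C)(OC(=O)/C(C)=C\C)CCC2=C1C(C)C | target

**Step count and risks**

Total steps: 12. Longest linear sequence: 12 steps (from 1).

Steps most likely to fail: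

1. Step 8. The acyloxy group may scramble between the 1,3- and 1,2-shifted gold species, the cation may close through C4 or be lost to Friedel–Crafts attack, and addition may occur in the extended instead of the compact mode. Fallback (oxygen brought in after the cycloaddition): from 13, Pd2(dba)3/PBu3/HCO2NH4 in THF should give the oxygen-free allene (3S)-2,6-dimethyl-3-(5-methylfuran-2-yl)octa-6,7-dien-4-one F1. The same gold catalyst should convert it into the des-acyloxy cycloadduct F2, the best-precedented substrate class for this cycloaddition. Diimide should reduce the bridge alkene to the monoene F3. mCPBA should epoxidise the remaining C4=C5 alkene from the face of the oxygen bridge to the epoxide F4. BF3·OEt2 should open the epoxide at C4, the carbon remote from the bridge oxygen, with hydride shift (Meinwald rearrangement) to the C5 ketone F5. DBU should open the bridge to the hydroxy dione F6, whose tertiary alkoxide (LiN(SiMe3)2, −78 °C) is acylated with the angelic mixed anhydride of step 6, which returns to the route at 18. This fallback addresses the scrambling and periselectivity; a wrong addition mode would not be repaired by it.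

2. Step 6. The lithium alkoxide of the tertiary aldol may cleave by retro-aldol reaction, the β-acyloxy ketone may eliminate, and the angelate may isomerise. Fallback (the Z alkene is built after the ester bond): from 11, 2-[bis(2,2,2-trifluoroethoxy)phosphoryl]propanoic acid and DCC (acylation through the phosphonoketene, no alkoxide) should give the phosphonate ester (6S)-3,7-dimethyl-6-(5-methylfuran-2-yl)-5-oxooct-1-yn-3-yl 2-[bis(2,2,2-trifluoroethoxy)phosphoryl]propanoate F7. Still–Gennari olefination with acetaldehyde (KN(SiMe3)2, 18-crown-6, THF, −78 °C) should then give the Z-configured ester and return to the route at 13.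

3. Step 11. The C5 ketone may be reduced in competition, and facial selectivity at C2 may be poor. Fallback (the C5 ketone stays masked during the reduction): from 16, TMSOTf/Et3N in CH2Cl2 should open the bridge with silylation of the C6 oxygen, so that no acyl transfer occurs, and give the C6 trimethylsilyl ether of 17, F8, which has a single ketone. (R)-Me-CBS/catecholborane should reduce it to the (2S)-alcohol F9. Bu4NF should then free the C6 alkoxide, which takes the angeloyl group from the C5 enol ester and returns to the route at 19.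

**Further compounds**

F1 | step 8 | (3S)-2,6-dimethyl-3-(5-methylfuran-2-yl)octa-6,7-dien-4-one | Cc1ccc([C@H](C(C)C)C(=O)CC(C)=C=C)o1
F2 | step 8 | 5,8-dimethyl-2-(propan-2-yl)-11-oxatricyclo[6.2.1.0(1,5)]undeca-6,9-dien-3-one, configured as 15 | C1=C[C@@]2(C)CC(=O)[C@@H](C(C)C)[C@]23O[C@@]1(C)C=C3
F3 | step 8 | 5,8-dimethyl-2-(propan-2-yl)-11-oxatricyclo[6.2.1.0(1,5)]undec-6-en-3-one, configured as 16 | C1=C[C@@]2(C)CC(=O)[C@@H](C(C)C)[C@]23O[C@@]1(C)CC3
F4 | step 8 | 6,7-epoxide of F3, epoxide oxygen on the face of the oxygen bridge | O1[C@@H]2[C@H]1[C@@]3(C)CC(=O)[C@@H](C(C)C)[C@]34O[C@@]2(C)CC4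
F5 | step 8 | 5,8-dimethyl-2-(propan-2-yl)-11-oxatricyclo[6.2.1.0(1,5)]undecane-3,7-dione, configured as 16 | O=C1C[C@@]2(C)CC(=O)[C@@H](C(C)C)[C@]23O[C@@]1(C)CC3
F6 | step 8 | (3aR,6S)-6-hydroxy-3a,6-dimethyl-1-(propan-2-yl)-3,3a,4,6,7,8-hexahydroazulene-2,5-dione | O=C1C[C@]2(C)CC(=O)[C@@](C)(O)CCC2=C1C(C)C
F7 | step 6 | (6S)-3,7-dimethyl-6-(5-methylfuran-2-yl)-5-oxooct-1-yn-3-yl 2-[bis(2,2,2-trifluoroethoxy)phosphoryl]propanoate | Cc1ccc([C@H](C(C)C)C(=O)CC(C)(OC(=O)C(C)P(=O)(OCC(F)(F)F)OCC(F)(F)F)C#C)o1
F8 | step 11 | (3aR,6S)-3a,6-dimethyl-2-oxo-1-(propan-2-yl)-6-(trimethylsilyloxy)-2,3,3a,6,7,8-hexahydroazulen-5-yl (2Z)-2-methylbut-2-enoate | C/C=C(/C)C(=O)OC1=C[C@@]2(C)CC(=O)C(C(C)C)=C2CC[C@]1(C)O[Si](C)(C)C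
F9 | step 11 | (2S,3aR,6S)-2-hydroxy-3a,6-dimethyl-1-(propan-2-yl)-6-(trimethylsilyloxy)-2,3,3a,6,7,8-hexahydroazulen-5-yl (2Z)-2-methylbut-2-enoate | C/C=C(/C)C(=O)OC1=C[C@@]2(C)C[C@H](O)C(C(C)C)=C2CC[C@]1(C)O[Si](C)(C)C
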